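**Plan**

- Chain numbering: C1 is the ester carbon and C20 the CHBr terminus; the oxolane ring holds O, C5, C6, C7 and C8.
- Retrosynthesis cuts C10–C11 (alkyne–alkenyl coupling), then C11=C12 (iodo-olefination), then C15–C16 (alkyl–allyl coupling), and last re-forms the C17–C20 σ bond, folding the bromodiene into a cyclobutene.
- The feature that allows this: C17=C18 is Z, C19=C20 is E and C20 carries Br, one substituent turned in and one turned out. Conrotatory opening of a cis-3,4-disubstituted cyclobutene (ring carbons C17–C20, carboxyl carbon C16) gives exactly this when bromine rotates outward.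
- Forward, bromodiene arm: 2-pyranone, photolactone, cis-bromo acid, ring opening (the four-membered ring is spent, none is formed), then ester, allylic alcohol, allylic bromide, coupling with a C12–C15 acetal Grignard reagent, aldehyde, E-alkenyl iodide.
- Forward, oxolane half: allylboration of pent-4-enal sets C5; the only ring closure is an aerobic cobalt 5-exo cyclisation that sets C8 trans to C5; acrylate cross-metathesis, hydrogenation, oxidation and alkyne homologation follow; a Sonogashira coupling joins the halves last.
- Alkene geometry: C17=C18 and C19=C20 come from torquoselectivity, C11=C12 from the Takai reaction; no later step uses strong base.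

Key step: step 3

Remark: compounds 2 and 4 are racemic, which is harmless because both of their stereocentres become sp2 carbons in step 3; the allylborane of step 10 is taken to be the enantiomer built from (−)-α-pinene.

**Route**

Step 1
Reactants: 1 2H-pyran-2-one
Product: 2 2-oxabicyclo[2.2.0]hex-5-en-3-one (cis-fused, racemic)
Conditions: hν (300 nm), Et2O (dilute), −10 °C, N2; kept cold in solution
Reagents that add atoms: none
Why: Irradiation closes the pyranone diene by photochemical disrotatory 4π electrocyclisation to the cis-fused bicyclic lactone, the established photoisomerisation of 2-pyranone, and the thermally labile product is handled only in cold dilute solution.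

Step 2
Reactants: 2 2-oxabicyclo[2.2.0]hex-5-en-3-one; 3 hydrogen bromide
Product: 4 cis-4-bromocyclobut-2-ene-1-carboxylic acid (racemic)
Conditions: HBr (1.05 equiv, in Et2O), Et2O, −40 → 0 °C; concentrated cold, used at once
Reagents that add atoms: none
Why: Acid-mediated alkyl–oxygen cleavage of the strained allylic lactone (hydrohalogenolysis, as known with hydrogen chloride) should proceed by ionisation of the protonated lactone at the allylic C–O bond and collapse of the ion pair on the face from which the carboxyl group departs, so that bromine replaces oxygen with retention and stays cis to the carboxylic acid.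

Step 3
Reactants: 4 cis-4-bromocyclobut-2-ene-1-carboxylic acid
Product: 5 (2Z,4E)-5-bromopenta-2,4-dienoic acid
Conditions: PhMe, 45 °C, dark
Reagents that add atoms: none
Why: Gentle warming triggers the thermally allowed conrotatory 4π electrocyclic ring opening, in which the C17–C20 σ bond breaks and the C17=C18 and C19=C20 π bonds form, driven by release of four-membered-ring strain. The closest known reaction type is the thermal opening of cis-4-halocyclobut-2-enecarboxylic acids to (2Z,4E)-5-halopenta-2,4-dienoic acids. No ring closes and no stereocentre is created; the two stereocentres of 4 are traded for two stereogenic double bonds. The selectivity needed is torquoselectivity, one sense of conrotation out of two. Bromine, a lone-pair donor, turns outward because inward rotation would press its filled orbitals against the breaking σ bond, and since the two substituents are cis the weakly directing carboxyl group is carried inward. Bromine therefore ends on an E alkene and C16 on a Z alkene, and no base, metal or light is present that could equilibrate the diene afterwards.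

Step 4
Reactants: 5 (2Z,4E)-5-bromopenta-2,4-dienoic acid
Product: 6 methyl (2Z,4E)-5-bromopenta-2,4-dienoate
Conditions: TMSCHN2 (1.2 equiv), PhMe/MeOH 4:1, 0 °C
Reagents that add atoms: (trimethylsilyl)diazomethane, C[Si](C)(C)C=[N+]=[N-]
Why: Methyl esterification by diazomethane released from TMSCHN2 in methanol is neutral and cold, so the acid is capped without base or heat that could isomerise the 2Z alkene.

Step 5
Reactants: 6 methyl (2Z,4E)-5-bromopenta-2,4-dienoate
Product: 7 (2Z,4E)-5-bromopenta-2,4-dien-1-ol
Conditions: i-Bu2AlH (2.3 equiv), CH2Cl2, −78 °C; aq. KNaC4H4O6 work-up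
Reagents that add atoms: none
Why: Low-temperature i-Bu2AlH reduction of a conjugated ester proceeds by 1,2-hydride delivery to the allylic alcohol and should leave the diene geometry and the alkenyl bromide untouched.

Step 6
Reactants: 7 (2Z,4E)-5-bromopenta-2,4-dien-1-ol
Product: 8 (1E,3Z)-1,5-dibromopenta-1,3-diene
Conditions: CBr4 (1.2 equiv), PPh3 (1.25 equiv), CH2Cl2, −30 → 0 °C; used directly
Reagents that add atoms: tetrabromomethane, BrC(Br)(Br)Br
Why: The Appel reaction converts the primary allylic alcohol into the bromide by SN2 displacement of an alkoxyphosphonium ion under neutral cold conditions, which should avoid allylic transposition and Z to E isomerisation.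

Step 7
Reactants: 8 (1E,3Z)-1,5-dibromopenta-1,3-diene; 9 2-(3-chloropropyl)-1,3-dioxolane
Product: 11 2-[(5Z,7E)-8-bromoocta-5,7-dien-1-yl]-1,3-dioxolane, via Grignard reagent 10 (not isolated)
Conditions: 9, Mg, THF, 50 °C; then added quickly to 8, Li2CuCl4 (3 mol%), THF, −78 → −30 °C
Reagents that add atoms: none
Why: Magnesium insertion into the primary chloride gives Grignard reagent 10, and the Li2CuCl4-catalysed Grignard allylic substitution, run in THF at low temperature with the Grignard in excess over copper, should pass through a dialkylcuprate that substitutes at the bromide-bearing carbon C16 (α attack) with retention of the Z alkene while the alkenyl C20–Br bond stays inert.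

Step 8
Reactants: 11 2-[(5Z,7E)-8-bromoocta-5,7-dien-1-yl]-1,3-dioxolane
Product: 12 (6Z,8E)-9-bromonona-6,8-dienal
Conditions: 2 M aq. HCl, THF, rt
Reagents that add atoms: water, O
Why: Acid-catalysed acetal hydrolysis releases the C12 aldehyde, and the isolated bromodiene carries no acid-labile function.

Step 9
Reactants: 12 (6Z,8E)-9-bromonona-6,8-dienal
Product: 13 (1E,3Z,9E)-1-bromo-10-iododeca-1,3,9-triene
Conditions: CrCl2 (6 equiv), CHI3 (2 equiv), THF/1,4-dioxane, 0 °C → rt, dark
Reagents that add atoms: iodoform, IC(I)I
Why: In the Takai olefination the geminal dichromium species formed from CHI3 and CrCl2 adds to the aldehyde and anti-periplanar elimination gives the E alkenyl iodide at C11=C12, while the alkenyl bromide is inert to CrCl2 in the absence of nickel.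

Step 10
Reactants: 14 pent-4-enal
Product: 16 (4S)-octa-1,7-dien-4-ol, via borinate ester 15 (not isolated)
Conditions: (+)-Ipc2B(allyl) (from (−)-α-pinene, 1 M in pentane), Et2O, −78 °C; then 3 M NaOH, 30% H2O2, 0 °C → rt
Reagents that add atoms: (+)-B-allyldiisopinocampheylborane, C=CCB([C@H]1C[C@H]2C[C@@H]([C@@H]1C)C2(C)C)[C@H]1C[C@H]2C[C@@H]([C@@H]1C)C2(C)C
Why: Brown asymmetric allylboration runs through a closed chair-like Zimmerman–Traxler transition state in which the isopinocampheyl groups from (−)-α-pinene direct the allyl group to the Re face of the aldehyde, which sets the carbinol carbon as (S) (the future C5), and oxidative work-up frees the alcohol from borinate 15.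

Step 11
Reactants: 16 (4S)-octa-1,7-dien-4-ol
Product: 17 [(2S,5S)-5-(prop-2-en-1-yl)oxolan-2-yl]methanol
Conditions: Co(modp)2 (modp = 1-morpholinocarbamoyl-4,4-dimethylpentane-1,3-dionate, 10 mol%), O2 (1 atm), t-BuOOH (10 mol%), i-PrOH, 55 °C
Reagents that add atoms: dioxygen, O=O
Why: In the Mukaiyama aerobic oxidative cyclisation the divalent cobalt catalyst engages the hydroxyl group and the bishomoallylic alkene (C8=C9 in target numbering) in a 5-exo ring closure with oxygenation of the terminal carbon, a reaction type that is typically highly 2,5-trans-selective for 1-substituted pent-4-en-1-ols because the C5 substituent sits pseudo-equatorial in the cyclisation transition state, so C8 is set by C5, while the homoallylic alkene cannot close a five-membered ring and survives.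

Step 12
Reactants: 17 [(2S,5S)-5-(prop-2-en-1-yl)oxolan-2-yl]methanol; 18 methyl acrylate
Product: 19 methyl (2E)-4-[(2S,5S)-5-(hydroxymethyl)oxolan-2-yl]but-2-enoate
Conditions: 18 (4 equiv), second-generation Grubbs catalyst RuCl2(=CHPh)(H2IMes)(PCy3) (3 mol%), CH2Cl2, 40 °C
Reagents that add atoms: none
Why: Olefin cross-metathesis between a terminal type 1 alkene and the electron-poor acrylate is selective for the cross product and should give the E enoate, and the ruthenium carbene tolerates the free primary alcohol.

Step 13
Reactants: 19 methyl (2E)-4-[(2S,5S)-5-(hydroxymethyl)oxolan-2-yl]but-2-enoate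
Product: 20 methyl 4-[(2R,5S)-5-(hydroxymethyl)oxolan-2-yl]butanoate
Conditions: H2 (1 atm), Pd/C (10% palladium on carbon), EtOAc, rt
Reagents that add atoms: none
Why: Heterogeneous catalytic hydrogenation saturates the conjugated C2=C3 double bond and touches neither the ester nor the oxolane stereocentres (the descriptor change at C5 is only a priority change).

Step 14
Reactants: 20 methyl 4-[(2R,5S)-5-(hydroxymethyl)oxolan-2-yl]butanoate
Product: 21 methyl 4-[(2R,5S)-5-formyloxolan-2-yl]butanoate
Conditions: TEMPO (10 mol%), PhI(OAc)2 (1.1 equiv), CH2Cl2, rt; used crude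
Reagents that add atoms: none
Why: The oxoammonium-mediated TEMPO/PhI(OAc)2 oxidation stops at the aldehyde and is nearly neutral, so the α-alkoxy stereocentre C8 should not epimerise.

Step 15
Reactants: 21 methyl 4-[(2R,5S)-5-formyloxolan-2-yl]butanoate
Product: 23 methyl 4-[(2R,5S)-5-ethynyloxolan-2-yl]butanoate, via diazoalkene 22 (not isolated)
Conditions: dimethyl (1-diazo-2-oxopropyl)phosphonate (1.3 equiv), K2CO3 (2 equiv), MeOH, 0 °C → rt
Reagents that add atoms: dimethyl (1-diazo-2-oxopropyl)phosphonate, COP(=O)(OC)C(=[N+]=[N-])C(C)=O
Why: In the Seyferth–Gilbert homologation with the Ohira–Bestmann reagent, methanolysis releases the dimethyl (diazomethyl)phosphonate anion, Horner–Wadsworth–Emmons-type olefination gives diazoalkene 22, and loss of N2 with 1,2-hydrogen shift delivers the terminal alkyne under carbonate conditions mild enough to preserve C8 and compatible with a methyl ester in methanol.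

Step 16
Reactants: 13 (1E,3Z,9E)-1-bromo-10-iododeca-1,3,9-triene; 23 methyl 4-[(2R,5S)-5-ethynyloxolan-2-yl]butanoate
Product: 24 methyl 4-[(2R,5S)-5-[(3E,9Z,11E)-12-bromododeca-3,9,11-trien-1-yn-1-yl]oxolan-2-yl]butanoate (CNP0231094.1)
Conditions: PdCl2(PPh3)2 (3 mol%), CuI (6 mol%), Et3N, THF, degassed, 0 °C → rt; 13 in slight excess
Reagents that add atoms: none
Why: In the Sonogashira coupling zerovalent palladium inserts into the alkenyl C–I bond far faster than into the alkenyl C–Br bond at room temperature and the copper acetylide of 23 transmetallates, so the C10–C11 bond should form with retention of the E geometry while C20–Br is kept.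

**Compound list**

1 | 2H-pyran-2-one | O=C1C=CC=CO1 | starting material
2 | 2-oxabicyclo[2.2.0]hex-5-en-3-one (cis-fused; racemic, (1S,4R) enantiomer drawn) | O=C1[C@@H]2C=C[C@@H]2O1 | intermediate
3 | hydrogen bromide | Br | starting material
4 | cis-4-bromocyclobut-2-ene-1-carboxylic acid (racemic, (1S,4S) enantiomer drawn) | OC(=O)[C@@H]1C=C[C@@H]1Br | intermediate
5 | (2Z,4E)-5-bromopenta-2,4-dienoic acid | OC(=O)/C=C\C=C\Br | intermediate
6 | methyl (2Z,4E)-5-bromopenta-2,4-dienoate | COC(=O)/C=C\C=C\Br | intermediate
7 | (2Z,4E)-5-bromopenta-2,4-dien-1-ol | OC/C=C\C=C\Br | intermediate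
8 | (1E,3Z)-1,5-dibromopenta-1,3-diene | BrC/C=C\C=C\Br | intermediate
9 | 2-(3-chloropropyl)-1,3-dioxolane | ClCCCC1OCCO1 | starting material
10 | [3-(1,3-dioxolan-2-yl)propyl]magnesium chloride | Cl[Mg]CCCC1OCCO1 | intermediate (not isolated)
11 | 2-[(5Z,7E)-8-bromoocta-5,7-dien-1-yl]-1,3-dioxolane | Br/C=C/C=C\CCCCC1OCCO1 | intermediate
12 | (6Z,8E)-9-bromonona-6,8-dienal | O=CCCCC/C=C\C=C\Br | intermediate
13 | (1E,3Z,9E)-1-bromo-10-iododeca-1,3,9-triene | I/C=C/CCCC/C=C\C=C\Br | intermediate
14 | pent-4-enal | C=CCCC=O | starting material
15 | (4S)-octa-1,7-dien-4-yl diisopinocampheylborinate | C=CC[C@H](CCC=C)OB([C@H]1C[C@H]2C[C@@H]([C@@H]1C)C2(C)C)[C@H]1C[C@H]2C[C@@H]([C@@H]1C)C2(C)C | intermediate (not isolated)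
16 | (4S)-octa-1,7-dien-4-ol | C=CC[C@@H](O)CCC=C | intermediate
17 | [(2S,5S)-5-(prop-2-en-1-yl)oxolan-2-yl]methanol (2,5-trans) | C=CC[C@@H]1CC[C@@H](CO)O1 | intermediate
18 | methyl acrylate | C=CC(=O)OC | starting material
19 | methyl (2E)-4-[(2S,5S)-5-(hydroxymethyl)oxolan-2-yl]but-2-enoate | COC(=O)/C=C/C[C@@H]1CC[C@@H](CO)O1 | intermediate
20 | methyl 4-[(2R,5S)-5-(hydroxymethyl)oxolan-2-yl]butanoate | COC(=O)CCC[C@@H]1CC[C@@H](CO)O1 | intermediate
21 | methyl 4-[(2R,5S)-5-formyloxolan-2-yl]butanoate | COC(=O)CCC[C@@H]1CC[C@@H](C=O)O1 | intermediate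
22 | methyl 4-[(2R,5S)-5-(2-diazoethenyl)oxolan-2-yl]butanoate | COC(=O)CCC[C@@H]1CC[C@@H](C=C=[N+]=[N-])O1 | intermediate (not isolated)
23 | methyl 4-[(2R,5S)-5-ethynyloxolan-2-yl]butanoate | COC(=O)CCC[C@@H]1CC[C@@H](C#C)O1 | intermediate
24 | methyl 4-[(2R,5S)-5-[(3E,9Z,11E)-12-bromododeca-3,9,11-trien-1-yn-1-yl]oxolan-2-yl]butanoate | COC(=O)CCC[C@@H]1CC[C@@H](C#C/C=C/CCCC/C=C\C=C\Br)O1 | target

**Count**

Total steps: 16. Longest linear sequence: 10 steps (steps 1–9, then step 16); the oxolane half is 6 steps (10–15).

**Steps most likely to fail**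

First, step 2. The lactone opening may lose its stereochemical course: backside attack of bromide would give the trans bromide, which would open to the wrong diene geometry. Free hydrogen bromide may also trigger early ring opening and acid-catalysed isomerisation of the Z acid. The fallback sets out from 2 and comes back at 4, replacing the protic acid by a silyl halide. Bromotrimethylsilane in CH2Cl2 at −78 → −20 °C should silylate the lactone carbonyl and deliver bromide within the ion pair to give trimethylsilyl cis-4-bromocyclobut-2-ene-1-carboxylate F1. Cold methanolysis of F1 then returns acid 4 without free hydrogen bromide ever being present.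

Second, step 7. The organocopper intermediate may deliver the alkyl group with allylic transposition (attack at C18 or C20 through a π-allyl species) or with partial Z to E leakage at C17=C18, and halogen–metal exchange at the alkenyl bromide may compete. The fallback sets out from 8 and comes back at 12, replacing the copper step by enolate and aza-enolate SN2 alkylations that have no transposition channel. The lithium enolate of tert-butyl acetate (LiN(i-Pr)2, THF, −78 °C) is alkylated by 8 to give tert-butyl (4Z,6E)-7-bromohepta-4,6-dienoate F2. Reduction with i-Bu2AlH gives (4Z,6E)-7-bromohepta-4,6-dien-1-ol F3, and I2, PPh3 and imidazole convert it into (1E,3Z)-1-bromo-7-iodohepta-1,3-diene F4. Alkylation of lithiated acetaldehyde N,N-dimethylhydrazone with F4 gives (6Z,8E)-9-bromonona-6,8-dienal N,N-dimethylhydrazone F5, and mild hydrolysis (aq. oxalic acid, Et2O) returns aldehyde 12.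

Third, step 16. Oxidative addition into the alkenyl bromide at C20 may compete with that into the iodide, and oxidative homocoupling of the alkyne may consume 23. The fallback sets out from 12 and 23 and comes back at 24, reversing the polarity of the partners and avoiding palladium. Aldehyde 12 is homologated with the Ohira–Bestmann reagent (K2CO3, MeOH) to (1E,3Z)-1-bromodeca-1,3-dien-9-yne F6. Alkyne 23 is brominated (N-bromosuccinimide, AgNO3 cat., acetone) to methyl 4-[(2R,5S)-5-(bromoethynyl)oxolan-2-yl]butanoate F7. Hydroboration of F6 with dicyclohexylborane (THF, 0 °C) should add selectively to the terminal alkyne and give [(1E,7Z,9E)-10-bromodeca-1,7,9-trien-1-yl]dicyclohexylborane F8. Coupling of F8 with F7 under Cu(acac)2 catalysis with NaOMe (THF, −15 °C → rt), a known alkenylborane–bromoalkyne enyne synthesis to which alkenyl bromides are inert, should then give 24.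

**Further compounds**

F1 | step 2 | trimethylsilyl cis-4-bromocyclobut-2-ene-1-carboxylate (racemic) | C[Si](C)(C)OC(=O)[C@@H]1C=C[C@@H]1Br
F2 | step 7 | tert-butyl (4Z,6E)-7-bromohepta-4,6-dienoate | CC(C)(C)OC(=O)CC/C=C\C=C\Br
F3 | step 7 | (4Z,6E)-7-bromohepta-4,6-dien-1-ol | OCCC/C=C\C=C\Br
F4 | step 7 | (1E,3Z)-1-bromo-7-iodohepta-1,3-diene | ICCC/C=C\C=C\Br
F5 | step 7 | (6Z,8E)-9-bromonona-6,8-dienal N,N-dimethylhydrazone | CN(C)/N=C/CCCC/C=C\C=C\Br
F6 | step 16 | (1E,3Z)-1-bromodeca-1,3-dien-9-yne | C#CCCCC/C=C\C=C\Br
F7 | step 16 | methyl 4-[(2R,5S)-5-(bromoethynyl)oxolan-2-yl]butanoate | COC(=O)CCC[C@@H]1CC[C@@H](C#CBr)O1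
F8 | step 16 | [(1E,7Z,9E)-10-bromodeca-1,7,9-trien-1-yl]dicyclohexylborane | Br/C=C/C=C\CCCC/C=C/B(C1CCCCC1)C1CCCCC1
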